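The earlier runs and the new flask were computed from invented constants; scatter was added.

Intermediate cannot go on rising past the moment when its feed from substrate has fallen to its drain, and that crossing is what the flask below must be asked for.

| setting | dusk | noon | flask |
|---|---|---|---|
| substrate | 0.75 M | 1.1 M | 1.5 M |
| partner | 0.90 equiv | 0.90 equiv | 0.900 equiv |
| protic impurity | 0.075 M | 0.075 M | 0.0750 M |
| free catalyst | 13 mol% | 13 mol% | 13 mol% |
| second catalyst | 5 mol% | 5 mol% | 5 mol% |
| remark | run made earlier | run made earlier |  |
| time |  |  | 12 h |

- dusk (time / h: intermediate / %, target / %): 1.33: 31, 1; 2.00: 37, 0; 2.50: 44, 1; 4.00: 60, 3; 5.00: 66, 2; 6.00: 70, 5; 10.0: 83, 8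
- noon (time / h: intermediate / %, target / %): 1.33: 39, 0; 2.00: 49, 0; 2.50: 56, 3; 4.00: 68, 3; 5.00: 71, 4; 6.00: 77, 8; 10.0: 75, 8

(readings scatter by 1.5 percentage points)

- the analysis behind the earlier runs scatters by 1.5 percentage points, standard deviation

- time up to 12 h at which intermediate stands highest
- the amount of intermediate, in percent of the substrate charged, at that time

Treat both steps as pseudo-first-order in fractions of the charge: substrate feeds intermediate with constant f, and intermediate drains with constant d. The peak then lies at ln(f/d)/(f−d), and its height in this reckoning is the ratio of the two, drain over feed, raised to the power ratio/(1−ratio). An error in f at fixed ratio therefore stretches the reckoned clock and leaves the reckoned height as it is. The runs and the flask share the partner equivalents and both catalyst loadings, so these are taken inside the constants. Substrate concentration differs from run to run, so f and d have to be carried over to the flask.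

The first readings give f as 0.290 h⁻¹ at dusk and 0.372 h⁻¹ at noon. The last readings give d: what stands neither as substrate nor as intermediate, spread over the late intermediate for the run's time less one feed lifetime. That gives 0.0211 h⁻¹ at dusk and 0.0412 h⁻¹ at noon, so in these readings d climbs faster than f.

Scaling f by concentration and d by its square gives, as an estimate for the flask, 0.507 h⁻¹ and 0.0766 h⁻¹. The crossing ratio, drain constant over feed constant, is 0.151. This reckoning puts the peak of the flask at 4.39 h and 71.4%, and in it a doubled ratio costs 12 percentage points.

The forecast stands later and higher than this reckoning, at 6.5 h (4.5 h to 8.5 h) and 78% (73% to 82%), holding that the “peak comes where formation equals loss”.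

The flask stands highest at 5.33 h with 72.9%, while 7.76% of its charge is still substrate.

    substrate + free catalyst → free catalyst + intermediate (k = 0.0410 M⁻¹ min⁻¹)
    partner + second catalyst + intermediate → second catalyst + target (k = 0.0140 M⁻² min⁻¹)
    partner + free catalyst + target → free catalyst + over-reaction product (k = 0.0430 M⁻² min⁻¹)
    partner + protic impurity → quenched reagent (k = 0.120 M⁻¹ min⁻¹)

For the neighbour flask with 20 mol% of second catalyst, scaling the drain with that loading carries the ratio from 0.151 to 0.604, which reckons a peak of 46.3%; that flask reached 51.1%.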